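**Retrosynthetic overview**

1. Ring letters: C is the central tetra-oxygenated benzene, F the chlorinated phenoxy ring on it, B and D the two rings ether-linked to C, G and H the trihydroxyphenyl groups carbon-bonded to B and D, A and E the outer trihydroxyphenoxy rings on B and D.
2. Feature the plan rests on: ring F is a 4-chloro-3,5-dihydroxyphenoxy ring, with Cl on the carbon between the two C–OH carbons and para to the ether oxygen; that oxygen sits on the ring C carbon lying between the two arm-bearing C–O carbons.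
3. Key disconnection: ring F is opened to the ethynyl ether of the ring C phenol plus 4-chloro-3-ethoxycyclobutenone (benzannulation). The crowded C–O bond therefore exists before ring F does, and Cl, OH, OEt and OAr arrive in their final positions without any chlorination of an electron-rich oligomer.
4. End game: global O-dealkylation, preceded by a twofold Ullmann etherification of the two ring C hydroxyls (freed from benzyl ethers) with an arm bromide holding rings A, B and G; the second copy supplies E, D and H.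
5. Order of rings: A, B, C and G are bought as benzenes. Ring B comes from 2-bromo-1,3-dimethoxybenzene by C–H borylation/oxidation, ring G is attached by Suzuki coupling at a C–I bond, ring A by Ullmann etherification. Ring F is the only ring constructed, before the arms are attached.

Key step: step 7

Remark on the chemistry: the target has no stereocentre, and rings G and H are symmetric about their biaryl axes, so no configuration has to be controlled. The ring F hydroxyl freed in the annulation is capped as an ethyl ether, so that ring F stays symmetric until the last step.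

**Route**

Step 1
Reactants: 1 2,6-dibromo-4-methoxyphenol
Product: 2 1,3-dibromo-5-methoxy-2-(methoxymethoxy)benzene
Conditions: MOMCl, i-Pr2NEt, CH2Cl2, 0 °C to rt
Reagents that add atoms: chloromethyl methyl ether, COCCl
Why: Williamson-type O-alkylation of an acidic 2,6-dibromophenol gives an acetal that masks the phenol during the copper step and is later removed without touching benzyl ethers.

Step 2
Reactants: 2 1,3-dibromo-5-methoxy-2-(methoxymethoxy)benzene
Product: 3 1,3-bis(benzyloxy)-5-methoxy-2-(methoxymethoxy)benzene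
Conditions: BnOH (6 equiv), CuI (20 mol %), 3,4,7,8-tetramethyl-1,10-phenanthroline (40 mol %), Cs2CO3, toluene, 110 °C
Reagents that add atoms: benzyl alcohol, OCc1ccccc1
Why: Ullmann-type copper-catalysed C–O coupling of an aryl bromide with a primary alcohol, run on two equivalent C–Br bonds, each of which has an ortho acetal oxygen that can assist the copper.

Step 3
Reactants: 3 1,3-bis(benzyloxy)-5-methoxy-2-(methoxymethoxy)benzene
Product: 4 2,6-bis(benzyloxy)-4-methoxyphenol
Conditions: HCl (3 M aq), MeOH/THF, 50 °C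
Reagents that add atoms: none
Why: acid-catalysed acetal cleavage (MOM removal) should free only the central phenol, since benzyl and methyl aryl ethers are inert to dilute acid.

Step 4
Reactants: 4 2,6-bis(benzyloxy)-4-methoxyphenol; 5 trichloroethylene
Product: 7 1,3-bis(benzyloxy)-2-{[(E)-1,2-dichloroethenyl]oxy}-5-methoxybenzene, via dichloroacetylene 6 (not isolated)
Conditions: 5 (3 equiv), K2CO3, DMF, 70 °C
Reagents that add atoms: none
Why: base-mediated O-vinylation of a phenol with trichloroethylene, in which dehydrochlorination gives dichloroacetylene and anti addition of the phenoxide sets the E alkene; the electrophile is small enough to reach an oxygen flanked by two benzyloxy groups.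

Step 5
Reactants: 7 1,3-bis(benzyloxy)-2-{[(E)-1,2-dichloroethenyl]oxy}-5-methoxybenzene
Product: 10 1,3-bis(benzyloxy)-2-(ethynyloxy)-5-methoxybenzene, via chloroethynyl ether 8 (not isolated), via lithium acetylide 9 (not isolated)
Conditions: n-BuLi (2.3 equiv), Et2O, −78 °C; aq NH4Cl, −78 to 0 °C; used at once
Reagents that add atoms: none
Why: the standard ynol ether synthesis from 1,2-dichlorovinyl ethers, by vinylic deprotonation with β-elimination of chloride, then Cl–Li exchange on the chloroalkyne and protonation; benzyl ethers and the arene C–H bonds are not attacked at −78 °C.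

Step 6
Reactants: 11 chloroacetyl chloride; 12 ethoxyacetylene
Product: 14 4-chloro-3-ethoxycyclobut-2-en-1-one (racemic), via chloroketene 13 (not isolated)
Conditions: Et3N (slow addition), 12 (2 equiv), Et2O/hexanes, 0 °C to rt
Reagents that add atoms: none
Why: ketene–ynol ether [2+2] cycloaddition of chloroketene generated by dehydrochlorination, in which the ketene carbonyl carbon bonds to the nucleophilic CH carbon of the alkyne, so Cl ends on C4 next to the ethoxy carbon; the one stereocentre is racemic and is lost in step 7.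

Step 7
Reactants: 10 1,3-bis(benzyloxy)-2-(ethynyloxy)-5-methoxybenzene; 14 4-chloro-3-ethoxycyclobut-2-en-1-one
Product: 19 5-[2,6-bis(benzyloxy)-4-methoxyphenoxy]-2-chloro-3-ethoxyphenol, via chlorovinylketene 15 (not isolated), via vinylcyclobutenone 16 (not isolated), via dienylketene 17 (not isolated), via chlorocyclohexadienone 18 (not isolated)
Conditions: 14 (1.5 equiv, in portions), toluene, 80 °C then 110 °C, sealed tube; crude stirred with K2CO3, MeOH, rt to cleave any O-acylated phenol
Reagents that add atoms: none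
Why: Proposed new method: thermal 4π electrocyclic opening of 14, with chlorine rotating outward, should give chlorovinylketene 15, whose ketene carbon is attacked by the electron-rich CH carbon of aryl ethynyl ether 10 in a regioselective [2+2] cycloaddition to vinylcyclobutenone 16. A second 4π opening gives dienylketene 17, and ring F then closes by 6π electrocyclisation (ketene carbon to the CHCl terminus, a six-membered carbocycle) to the 6-chlorodienone 18, which tautomerises to phenol 19. The closest known reaction type is the Danheiser benzannulation of cyclobutenones with alkyl and silyl ynol ethers; the extension is to an aryl ethynyl ether, which is less nucleophilic but has no β-hydrogen for retro-ene loss, and to a cyclobutenone carrying one chlorine at C4. No stereocentre survives, because the transient sp3 carbons of 16 and 18 (racemic) become aromatic. Only one regiochemistry is needed: the polarisation of the ynol ether places the aryloxy carbon meta to the new OH and para to the CHCl carbon, and the single chlorine, which in 14 sits between the carbonyl and the ethoxy carbon, is delivered between C–OH and C–OEt with one hydrogen left for aromatisation.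

Step 8
Reactants: 19 5-[2,6-bis(benzyloxy)-4-methoxyphenoxy]-2-chloro-3-ethoxyphenol
Product: 20 1,3-bis(benzyloxy)-2-(4-chloro-3,5-diethoxyphenoxy)-5-methoxybenzene
Conditions: EtI, K2CO3, DMF, 50 °C
Reagents that add atoms: iodoethane, CCI
Why: Williamson ether synthesis on the only free phenol protects ring F for the copper step and makes the ring symmetric.

Step 9
Reactants: 20 1,3-bis(benzyloxy)-2-(4-chloro-3,5-diethoxyphenoxy)-5-methoxybenzene
Product: 21 2-(4-chloro-3,5-diethoxyphenoxy)-5-methoxybenzene-1,3-diol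
Conditions: BCl3 (5 equiv), pentamethylbenzene (6 equiv), CH2Cl2, −78 °C; MeOH quench
Reagents that add atoms: none
Why: Lewis acid debenzylation with a non-basic cation scavenger should remove both benzyl groups at −78 °C while methyl and ethyl aryl ethers, the diaryl ether and the aryl chloride, which hydrogenolysis would endanger, remain.

Step 10
Reactants: 22 2-bromo-1,3-dimethoxybenzene
Product: 24 4-bromo-3,5-dimethoxyphenol, via aryl pinacol boronate 23 (not isolated)
Conditions: [Ir(OMe)(cod)]2 (1.5 mol %), 4,4′-di-tert-butyl-2,2′-bipyridine (3 mol %), B2pin2, THF, 80 °C; then KHSO5 (as 2KHSO5·KHSO4·K2SO4), acetone/H2O, rt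
Reagents that add atoms: potassium peroxymonosulfate, [K+].[O-]S(=O)(=O)OO
Why: sterically controlled iridium-catalysed C–H borylation occurs at the only C–H without an ortho substituent (para to Br) and tolerates the bromide, and oxidation of the C–B bond in the same pot gives the phenol.

Step 11
Reactants: 24 4-bromo-3,5-dimethoxyphenol
Product: 25 4-bromo-2-iodo-3,5-dimethoxyphenol
Conditions: NIS (1.0 equiv), MeCN, 0 °C, dark
Reagents that add atoms: N-iodosuccinimide, O=C1CCC(=O)N1I
Why: electrophilic aromatic iodination ortho to the phenol; the two free positions are equivalent, so regiochemistry is not in question and one equivalent of reagent limits di-iodination.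

Step 12
Reactants: 25 4-bromo-2-iodo-3,5-dimethoxyphenol; 26 (2,4,6-trimethoxyphenyl)boronic acid
Product: 27 4-bromo-3,5-dimethoxy-2-(2,4,6-trimethoxyphenyl)phenol
Conditions: 26 (1.5 equiv), Pd(OAc)2 (5 mol %), SPhos (10 mol %), K3PO4, toluene/H2O, 60 °C
Reagents that add atoms: none
Why: Suzuki–Miyaura coupling with a dialkylbiarylphosphine suited to tetra-ortho-substituted biaryls; oxidative addition at C–I should precede that at the equally hindered C–Br bond, which is kept for step 14.

Step 13
Reactants: 27 4-bromo-3,5-dimethoxy-2-(2,4,6-trimethoxyphenyl)phenol; 28 2-iodo-1,3,5-trimethoxybenzene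
Product: 29 2-bromo-1,3-dimethoxy-4-(2,4,6-trimethoxyphenyl)-5-(2,4,6-trimethoxyphenoxy)benzene
Conditions: 28 (2 equiv), CuI (20 mol %), N,N-dimethylglycine hydrochloride (60 mol %), Cs2CO3, 1,4-dioxane, 90 °C
Reagents that add atoms: none
Why: Ullmann diaryl ether synthesis at a temperature where the aryl iodide couples and the electron-rich 2,6-dimethoxyaryl bromide of 27 and 29 should not, with the iodide in excess to suppress self-condensation.

Step 14
Reactants: 21 2-(4-chloro-3,5-diethoxyphenoxy)-5-methoxybenzene-1,3-diol; 29 2-bromo-1,3-dimethoxy-4-(2,4,6-trimethoxyphenyl)-5-(2,4,6-trimethoxyphenoxy)benzene (2 equivalents react)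
Product: 30 1,3-bis[2,6-dimethoxy-3-(2,4,6-trimethoxyphenyl)-4-(2,4,6-trimethoxyphenoxy)phenoxy]-2-(4-chloro-3,5-diethoxyphenoxy)-5-methoxybenzene
Conditions: 29 (2.5 equiv), CuI (40 mol %), 2,2,6,6-tetramethylheptane-3,5-dione (80 mol %), Cs2CO3, NMP, 120 °C, Ar
Reagents that add atoms: none
Why: twofold Ullmann diaryl ether synthesis of the two equivalent ring C phenoxides with a 2-bromo-1,3-dimethoxyarene, the coupling type used for phloroglucinol aryl ethers, with a diketone ligand suited to electron-rich aryl bromides; the flanked aryl chloride of ring F is inert to copper.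

Step 15
Reactants: 30 1,3-bis[2,6-dimethoxy-3-(2,4,6-trimethoxyphenyl)-4-(2,4,6-trimethoxyphenoxy)phenoxy]-2-(4-chloro-3,5-diethoxyphenoxy)-5-methoxybenzene
Product: 31 4-(4-chloro-3,5-dihydroxyphenoxy)-3,5-bis[2,6-dihydroxy-3-(2,4,6-trihydroxyphenyl)-4-(2,4,6-trihydroxyphenoxy)phenoxy]phenol (CNP0275555.0)
Conditions: BBr3 (about 3 equiv per ether), CH2Cl2, −78 °C to rt; MeOH then H2O; Sephadex LH-20 under Ar
Reagents that add atoms: none
Why: Lewis acid cleavage of aryl alkyl ethers by BBr3 should remove the 17 methyl and 2 ethyl groups, while diaryl ethers, the biaryl bonds and the aryl chloride are not cleaved by this reagent.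

**Compound list**

1 | 2,6-dibromo-4-methoxyphenol | COc1cc(Br)c(O)c(Br)c1 | starting material
2 | 1,3-dibromo-5-methoxy-2-(methoxymethoxy)benzene | COCOc1c(Br)cc(OC)cc1Br | intermediate
3 | 1,3-bis(benzyloxy)-5-methoxy-2-(methoxymethoxy)benzene | COCOc1c(OCc2ccccc2)cc(OC)cc1OCc1ccccc1 | intermediate
4 | 2,6-bis(benzyloxy)-4-methoxyphenol | COc1cc(OCc2ccccc2)c(O)c(OCc2ccccc2)c1 | intermediate
5 | trichloroethylene | ClC=C(Cl)Cl | starting material
6 | dichloroacetylene (not isolated) | ClC#CCl | intermediate
7 | 1,3-bis(benzyloxy)-2-{[(E)-1,2-dichloroethenyl]oxy}-5-methoxybenzene | Cl/C=C(/Cl)Oc1c(OCc2ccccc2)cc(OC)cc1OCc1ccccc1 | intermediate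
8 | 1,3-bis(benzyloxy)-2-[(chloroethynyl)oxy]-5-methoxybenzene (not isolated) | ClC#COc1c(OCc2ccccc2)cc(OC)cc1OCc1ccccc1 | intermediate
9 | {[2,6-bis(benzyloxy)-4-methoxyphenoxy]ethynyl}lithium (not isolated) | [Li]C#COc1c(OCc2ccccc2)cc(OC)cc1OCc1ccccc1 | intermediate
10 | 1,3-bis(benzyloxy)-2-(ethynyloxy)-5-methoxybenzene | C#COc1c(OCc2ccccc2)cc(OC)cc1OCc1ccccc1 | intermediate
11 | chloroacetyl chloride | ClCC(=O)Cl | starting material
12 | ethoxyacetylene | CCOC#C | starting material
13 | chloroketene (not isolated) | ClC=C=O | intermediate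
14 | 4-chloro-3-ethoxycyclobut-2-en-1-one (racemic) | CCOC1=CC(=O)C1Cl | intermediate
15 | (3Z)-4-chloro-3-ethoxybuta-1,3-dien-1-one, Cl trans to the ketene carbon (not isolated) | O=C=C/C(OCC)=C/Cl | intermediate
16 | 3-[2,6-bis(benzyloxy)-4-methoxyphenoxy]-4-[(Z)-2-chloro-1-ethoxyethenyl]cyclobut-2-en-1-one (racemic, not isolated) | O=C1C=C(Oc2c(OCc3ccccc3)cc(OC)cc2OCc2ccccc2)C1/C(OCC)=C/Cl | intermediate
17 | (3E,5Z)-3-[2,6-bis(benzyloxy)-4-methoxyphenoxy]-6-chloro-5-ethoxyhexa-1,3,5-trien-1-one (not isolated) | O=C=C/C(Oc1c(OCc2ccccc2)cc(OC)cc1OCc1ccccc1)=C\C(OCC)=C\Cl | intermediate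
18 | 3-[2,6-bis(benzyloxy)-4-methoxyphenoxy]-6-chloro-5-ethoxycyclohexa-2,4-dien-1-one (racemic, not isolated) | O=C1C=C(Oc2c(OCc3ccccc3)cc(OC)cc2OCc2ccccc2)C=C(OCC)C1Cl | intermediate
19 | 5-[2,6-bis(benzyloxy)-4-methoxyphenoxy]-2-chloro-3-ethoxyphenol | CCOc1cc(Oc2c(OCc3ccccc3)cc(OC)cc2OCc2ccccc2)cc(O)c1Cl | intermediate
20 | 1,3-bis(benzyloxy)-2-(4-chloro-3,5-diethoxyphenoxy)-5-methoxybenzene | CCOc1cc(Oc2c(OCc3ccccc3)cc(OC)cc2OCc2ccccc2)cc(OCC)c1Cl | intermediate
21 | 2-(4-chloro-3,5-diethoxyphenoxy)-5-methoxybenzene-1,3-diol | CCOc1cc(Oc2c(O)cc(OC)cc2O)cc(OCC)c1Cl | intermediate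
22 | 2-bromo-1,3-dimethoxybenzene | COc1cccc(OC)c1Br | starting material
23 | 2-(4-bromo-3,5-dimethoxyphenyl)-4,4,5,5-tetramethyl-1,3,2-dioxaborolane (not isolated) | COc1cc(B2OC(C)(C)C(C)(C)O2)cc(OC)c1Br | intermediate
24 | 4-bromo-3,5-dimethoxyphenol | COc1cc(O)cc(OC)c1Br | intermediate
25 | 4-bromo-2-iodo-3,5-dimethoxyphenol | COc1cc(O)c(I)c(OC)c1Br | intermediate
26 | (2,4,6-trimethoxyphenyl)boronic acid | COc1cc(OC)c(B(O)O)c(OC)c1 | starting material
27 | 4-bromo-3,5-dimethoxy-2-(2,4,6-trimethoxyphenyl)phenol | COc1cc(OC)c(-c2c(O)cc(OC)c(Br)c2OC)c(OC)c1 | intermediate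
28 | 2-iodo-1,3,5-trimethoxybenzene | COc1cc(OC)c(I)c(OC)c1 | starting material
29 | 2-bromo-1,3-dimethoxy-4-(2,4,6-trimethoxyphenyl)-5-(2,4,6-trimethoxyphenoxy)benzene (arm bromide, rings A, B, G) | COc1cc(OC)c(Oc2cc(OC)c(Br)c(OC)c2-c2c(OC)cc(OC)cc2OC)c(OC)c1 | intermediate
30 | 1,3-bis[2,6-dimethoxy-3-(2,4,6-trimethoxyphenyl)-4-(2,4,6-trimethoxyphenoxy)phenoxy]-2-(4-chloro-3,5-diethoxyphenoxy)-5-methoxybenzene | COc1cc(OC)c(Oc2cc(OC)c(Oc3cc(OC)cc(Oc4c(OC)cc(Oc5c(OC)cc(OC)cc5OC)c(-c5c(OC)cc(OC)cc5OC)c4OC)c3Oc3cc(OCC)c(Cl)c(OCC)c3)c(OC)c2-c2c(OC)cc(OC)cc2OC)c(OC)c1 | intermediate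
31 | 4-(4-chloro-3,5-dihydroxyphenoxy)-3,5-bis[2,6-dihydroxy-3-(2,4,6-trihydroxyphenyl)-4-(2,4,6-trihydroxyphenoxy)phenoxy]phenol (CNP0275555.0) | Oc1cc(O)c(Oc2cc(O)c(Oc3cc(O)cc(Oc4c(O)cc(Oc5c(O)cc(O)cc5O)c(-c5c(O)cc(O)cc5O)c4O)c3Oc3cc(O)c(Cl)c(O)c3)c(O)c2-c2c(O)cc(O)cc2O)c(O)c1 | target

**Step count**

Total: 15 steps. Longest linear sequence: 10 steps (1 to 31 through steps 1–5, 7–9, 14 and 15). The arm branch (steps 10–13) and the cyclobutenone branch (step 6) join it.

**Steps most likely to fail**

Step 7 (benzannulation). The aryl ethynyl ether may oligomerise or be consumed by traces of acid before 14 opens, or the chlorovinylketene may dimerise, so that ring F does not form. The fallback uses known chemistry, sets out from 4 and comes back at 20: ring F is taken as a benzene and joined by copper-catalysed arylation of the hindered phenol with an unhindered aryl bromide. 2-Chlororesorcinol is O-ethylated (EtI, K2CO3, DMF) to 2-chloro-1,3-diethoxybenzene F1. Iridium-catalysed C–H borylation ([Ir(OMe)(cod)]2, 4,4′-di-tert-butyl-2,2′-bipyridine, B2pin2, THF, 80 °C) at the only C–H without an ortho neighbour should give 2-(4-chloro-3,5-diethoxyphenyl)-4,4,5,5-tetramethyl-1,3,2-dioxaborolane F2. CuBr2 in MeOH/H2O at 80 °C should convert it to 5-bromo-2-chloro-1,3-diethoxybenzene F3. F3 and 4 with CuI, picolinic acid, K3PO4 in DMSO at 100 °C should then give 20, the C–Br bond reacting and the flanked C–Cl bond not.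

Step 14 (twofold etherification). After the first arylation the remaining ring C phenoxide may couple too slowly against three large aryl groups, while 29 is lost by reductive debromination and 21 by oxidation. The fallback sets out from 21 (using 24, 26 and 28) and comes back at 30: the arms are grown on ring C in two directions from a small ring B unit. Phenol 24 is benzylated (BnBr, K2CO3, DMF) to 5-(benzyloxy)-2-bromo-1,3-dimethoxybenzene F4, which lacks the aryl and aryloxy groups that buttress the methoxy groups of 29. Twofold Ullmann etherification of 21 with F4 under the conditions of step 14 should give 1,3-bis[4-(benzyloxy)-2,6-dimethoxyphenoxy]-2-(4-chloro-3,5-diethoxyphenoxy)-5-methoxybenzene F5. BCl3 and pentamethylbenzene at −78 °C should free the two outer phenols, giving 4,4′-{[2-(4-chloro-3,5-diethoxyphenoxy)-5-methoxy-1,3-phenylene]bis(oxy)}bis(3,5-dimethoxyphenol) F6. NIS (2 equiv) should iodinate each phenol ring once ortho to OH, giving the corresponding bis(2-iodo-3,5-dimethoxyphenol) F7. Twofold Suzuki–Miyaura coupling with 26 (Pd(OAc)2, SPhos, K3PO4) gives the bis[3,5-dimethoxy-2-(2,4,6-trimethoxyphenyl)phenol] F8, and twofold Ullmann etherification with 28 (conditions of step 13) then gives 30.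

Step 12 (Suzuki coupling). Base-mediated protodeboronation of 26 may outrun transmetalation at the crowded palladium centre, and on long heating the C–Br bond may begin to couple. The fallback sets out from 25 and comes back at 27: a Negishi coupling that needs no aqueous base. Phenol 25 is protected (MOMCl, i-Pr2NEt, CH2Cl2) as 2-bromo-4-iodo-1,3-dimethoxy-5-(methoxymethoxy)benzene F9. 1,3,5-Trimethoxybenzene is lithiated (n-BuLi, THF, 0 °C) and transmetalated with ZnCl2 to chloro(2,4,6-trimethoxyphenyl)zinc F10. Pd2(dba)3 and SPhos in THF at 40 °C should couple F10 at the C–I bond of F9 to give 2-bromo-1,3-dimethoxy-5-(methoxymethoxy)-4-(2,4,6-trimethoxyphenyl)benzene F11, and HCl in MeOH returns 27.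

**Further compounds**

F1 | step 7 | 2-chloro-1,3-diethoxybenzene | CCOc1cccc(OCC)c1Cl
F2 | step 7 | 2-(4-chloro-3,5-diethoxyphenyl)-4,4,5,5-tetramethyl-1,3,2-dioxaborolane | CCOc1cc(B2OC(C)(C)C(C)(C)O2)cc(OCC)c1Cl
F3 | step 7 | 5-bromo-2-chloro-1,3-diethoxybenzene | CCOc1cc(Br)cc(OCC)c1Cl
F4 | step 14 | 5-(benzyloxy)-2-bromo-1,3-dimethoxybenzene | COc1cc(OCc2ccccc2)cc(OC)c1Br
F5 | step 14 | 1,3-bis[4-(benzyloxy)-2,6-dimethoxyphenoxy]-2-(4-chloro-3,5-diethoxyphenoxy)-5-methoxybenzene | CCOc1cc(Oc2c(Oc3c(OC)cc(OCc4ccccc4)cc3OC)cc(OC)cc2Oc2c(OC)cc(OCc3ccccc3)cc2OC)cc(OCC)c1Cl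
F6 | step 14 | 4,4′-{[2-(4-chloro-3,5-diethoxyphenoxy)-5-methoxy-1,3-phenylene]bis(oxy)}bis(3,5-dimethoxyphenol) | CCOc1cc(Oc2c(Oc3c(OC)cc(O)cc3OC)cc(OC)cc2Oc2c(OC)cc(O)cc2OC)cc(OCC)c1Cl
F7 | step 14 | 4,4′-{[2-(4-chloro-3,5-diethoxyphenoxy)-5-methoxy-1,3-phenylene]bis(oxy)}bis(2-iodo-3,5-dimethoxyphenol) | CCOc1cc(Oc2c(Oc3c(OC)cc(O)c(I)c3OC)cc(OC)cc2Oc2c(OC)cc(O)c(I)c2OC)cc(OCC)c1Cl
F8 | step 14 | 4,4′-{[2-(4-chloro-3,5-diethoxyphenoxy)-5-methoxy-1,3-phenylene]bis(oxy)}bis[3,5-dimethoxy-2-(2,4,6-trimethoxyphenyl)phenol] | CCOc1cc(Oc2c(Oc3c(OC)cc(O)c(-c4c(OC)cc(OC)cc4OC)c3OC)cc(OC)cc2Oc2c(OC)cc(O)c(-c3c(OC)cc(OC)cc3OC)c2OC)cc(OCC)c1Cl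
F9 | step 12 | 2-bromo-4-iodo-1,3-dimethoxy-5-(methoxymethoxy)benzene | COCOc1cc(OC)c(Br)c(OC)c1I
F10 | step 12 | chloro(2,4,6-trimethoxyphenyl)zinc | COc1cc(OC)c([Zn]Cl)c(OC)c1
F11 | step 12 | 2-bromo-1,3-dimethoxy-5-(methoxymethoxy)-4-(2,4,6-trimethoxyphenyl)benzene | COCOc1cc(OC)c(Br)c(OC)c1-c1c(OC)cc(OC)cc1OC
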